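Everything rests on cutting one bond of a bridged diketone instead of closing the cyclooctane end to end. In the target, the butenolide α-carbon (bearing the lactone C=O) and the CH(OAc) carbon are 1,4-related on the eight-membered ring. Bonding the lactone carbonyl carbon to the ring CH2 beside CH(OAc) folds that ring into a bicyclo[3.3.1]nonane-2,9-dione. Methoxide cleaves this bridge bond by retro-Claisen fragmentation and delivers, in one operation, the cyclooctanone, the ester at the future butenolide α-carbon and stereocentres fixed earlier on six-membered rings. The precursor 19 is a cyclopropane-fused dione carrying methyl, CH2OPMB and the citronellal-derived chain, assembled by one enamine α,α′-annulation.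

Key step: step 11

Locants for 18, 19, F2 and F3: C1 = bridgehead between the two carbonyls, C2 = ring ketone, C3 = side-chain carbon, C4 = CH2OPMB carbon, C5 = second bridgehead, C6–C7 = cyclopropane fusion, C8 = CHMe, C9 = bridge ketone. Ring A = C1–C5 plus C9, ring B = C5–C8, C1 and C9. Exo means on the side of C9.

Assumption: C4 of 19 is drawn exo, as a chair-like [3,3] shift of the E acid chloride predicts (a Z acid chloride would cyclise onto its own ether oxygen); C4 and C5 become sp2 in the butenolide, so their configuration never reaches the target.

Step 1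
Reactants: 1 cyclohex-2-en-1-one
Product: 3 (S)-3-methylcyclohexan-1-one, via methylzinc enolate 2 (not isolated)
Conditions: Me2Zn (1.2 equiv), Cu(OTf)2 (1 mol %), phosphoramidite from (S)-BINOL and bis[(R)-1-phenylethyl]amine (2 mol %, the antipode that leads to the S ketone), PhMe, −30 °C; then 1 M HCl
Reagents that add atoms: dimethylzinc, C[Zn]C
Why: Copper-catalysed asymmetric conjugate addition of a dialkylzinc with a phosphoramidite ligand, in which the chiral copper complex transfers methyl to one enantiotopic face of the enone and thereby sets the S methyl-bearing centre; enolate 2 has its double bond toward that centre, so it is protonated rather than dehydrogenated, which would erase the centre.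

Step 2
Reactants: 3 (S)-3-methylcyclohexan-1-one
Product: 5 (S)-5-methylcyclohex-2-en-1-one, via kinetic lithium enolate 4 (not isolated)
Conditions: LiN(i-Pr)2 (LDA, 1.1 equiv), THF, −78 °C; then N-tert-butylbenzenesulfinimidoyl chloride (1.2 equiv), −78 °C
Reagents that add atoms: none
Why: Mukaiyama one-pot dehydrogenation: kinetic deprotonation takes the less hindered C6 proton remote from the methyl group, enolate 4 attacks sulfur and the adduct undergoes intramolecular syn elimination, so the C=C forms on the side away from the stereocentre, which stays untouched, while any enolate formed on the other side ends as achiral 3-methylcyclohex-2-enone and is removed by chromatography.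

Step 3
Reactants: 5 (S)-5-methylcyclohex-2-en-1-one
Product: 6 (R)-9-methyl-1,4-dioxaspiro[4.5]dec-7-ene
Conditions: HOCH2CH2OH (3 equiv), p-TsOH·H2O (5 mol %), PhH, reflux, Dean–Stark
Reagents that add atoms: ethane-1,2-diol, OCCO
Why: Deconjugative acetalisation under strong-acid, water-removing conditions: the oxocarbenium ion equilibrates through the linear dienol ether, α-protonation moves the double bond to the β,γ-position and the glycol traps the more stable unconjugated acetal, a behaviour well known for cyclohexenones, without involving the methyl-bearing carbon.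

Step 4
Reactants: 6 (R)-9-methyl-1,4-dioxaspiro[4.5]dec-7-ene
Product: 7 (1R,5R,6S)-5-methylspiro[bicyclo[4.1.0]heptane-3,2'-[1,3]dioxolane] (cyclopropane trans to methyl)
Conditions: Et2Zn (1.5 equiv), CH2I2 (3 equiv), CH2Cl2, −10 °C → rt
Reagents that add atoms: diiodomethane, ICI
Why: Furukawa-modified Simmons–Smith cyclopropanation, concerted and syn on the alkene: in the half-chair with a pseudo-equatorial methyl group the axial dioxolane oxygen coordinates the zinc carbenoid and delivers CH2 to its own face, which is the face opposite the methyl group, so both new ring-fusion centres are set trans to methyl by steric and directing effects acting together.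

Step 5
Reactants: 7 cyclopropyl acetal
Product: 8 (1R,5R,6S)-5-methylbicyclo[4.1.0]heptan-3-one
Conditions: 1 M HCl, THF, rt
Reagents that add atoms: water, O
Why: Acid-catalysed acetal hydrolysis under conditions too mild to open an unactivated cyclopropane, with no stereocentre α to the liberated ketone.

Step 6
Reactants: 8 (1R,5R,6S)-5-methylbicyclo[4.1.0]heptan-3-one
Product: 9 1-[(1S,5R,6S)-5-methylbicyclo[4.1.0]hept-2-en-3-yl]pyrrolidine
Conditions: pyrrolidine (1.5 equiv), p-TsOH (cat.), PhMe, reflux, Dean–Stark; concentrated and used crude
Reagents that add atoms: pyrrolidine, C1CCNC1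
Why: Stork enamine formation with azeotropic water removal; the two double-bond isomers interconvert, and the one drawn, conjugated with the cyclopropane and flanked by a tied-back cyclopropane CH instead of CHMe, is the less hindered nucleophile.

Step 7
Reactants: 10 (R)-citronellal
Product: 11 (R,E)-N-cyclohexyl-3,7-dimethyloct-6-en-1-imine
Conditions: c-HexNH2 (1.0 equiv), MgSO4, Et2O, 0 °C → rt
Reagents that add atoms: cyclohexylamine, NC1CCCCC1
Why: Condensation of an aldehyde with a primary amine to the aldimine needed for a directed aldol reaction, under neutral drying conditions that leave the β-stereocentre and the alkene alone.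

Step 8
Reactants: 11 citronellal cyclohexylimine; 12 2-[(4-methoxyphenyl)methoxy]acetaldehyde
Product: 15 (E)-4-[(4-methoxybenzyl)oxy]-2-[(2R)-6-methylhept-5-en-2-yl]but-2-enal, via lithiated imine 13 (not isolated), via lithium aldolate 14 (not isolated)
Conditions: LiN(i-Pr)2 (LDA, 1.05 equiv), THF, 0 °C; 12, −78 °C; then aq. oxalic acid, THF, rt
Reagents that add atoms: water, O
Why: Wittig directed aldol condensation: the preformed azaenolate 13 adds to the more electrophilic alkoxy aldehyde 12 without self-condensation, and aqueous oxalic acid converts aldolate 14 by loss of water through its enamine tautomer and imine hydrolysis into the conjugated enal, the E isomer being favoured thermodynamically, so that the two transient aldol centres disappear and the citronellal centre, which is not acidic, is retained.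

Step 9
Reactants: 15 E enal
Product: 16 (E)-4-[(4-methoxybenzyl)oxy]-2-[(2R)-6-methylhept-5-en-2-yl]but-2-enoic acid
Conditions: NaClO2, NaH2PO4, 2-methylbut-2-ene (excess), t-BuOH–H2O, 0 °C → rt
Reagents that add atoms: sodium chlorite, [Na+].[O-]Cl=O
Why: Pinnick oxidation, specific for the aldehyde, with excess 2-methylbut-2-ene intercepting HOCl so that the trisubstituted alkene, the enoate double bond and the anisyl ring are spared.

Step 10
Reactants: 16 E acid; 9 norcaranone pyrrolidine enamine
Product: 19 cyclopropane-fused bicyclo[3.3.1]nonane-2,9-dione (8-endo-methyl; 6,7-exo-cyclopropane; 4-exo-CH2OPMB; 3-exo-[(2R)-6-methylhept-5-en-2-yl]), via acid chloride 17 (not isolated), via bicyclic iminium chloride 18 (not isolated)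
Conditions: 16, 1-chloro-N,N,2-trimethylprop-1-en-1-amine (Ghosez's reagent, 1.0 equiv), PhMe, 0 °C → rt; solution added slowly to 9 in PhMe, 80 °C → reflux; then H2O, rt; dried extract, DBU (cat.), PhMe, rt
Reagents that add atoms: water, O
Why: Stork-type enamine α,α′-annulation with an α,β-unsaturated acid chloride, made under neutral conditions with Ghosez's reagent to spare PMB ether and alkene: N-acylation of 9 and a chair-like [3,3] shift bond the β-carbon of 17 to the enamine carbon next to the cyclopropane on the face anti to the cyclopropane CH2 (sets C5 and, from the E alkene, C4 exo), the isomerised enamine then closes onto the resulting ketene at the carbon next to CHMe, necessarily on the same face (sets C1 and leaves methyl endo, cyclopropane exo), and C3, α to the ring ketone, is brought under thermodynamic control by catalytic DBU and takes the equatorial exo position because an endo chain would run into ring B.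

Step 11
Reactants: 19 cyclopropane-fused bicyclo[3.3.1]nonane-2,9-dione
Product: 20 methyl 3-{[(4-methoxybenzyl)oxy]methyl}-7-methyl-4-[(2R)-6-methylhept-5-en-2-yl]-5-oxobicyclo[6.1.0]nonane-2-carboxylate (ester, CH2OPMB, side chain and cyclopropane CH2 on one ring face; methyl on the other)
Conditions: NaOMe (1.1 equiv), MeOH–THF, −20 → 0 °C; AcOH quench at 0 °C
Reagents that add atoms: sodium methoxide, [Na+].[O-]C
Why: Methoxide adds to the bridge carbonyl C9, the more electrophilic ketone because rehybridisation relieves the angle strain of the one-carbon bridge, and the tetrahedral alkoxide collapses by breaking C9–C1, the only bond whose electrons can flow into the C2 carbonyl, giving the C1=C2 enolate that methanol protonates (retro-Claisen cleavage of a β-diketone). The closest known reaction is the alkoxide or hydroxide opening of bicyclo[3.3.1]nonane-2,9-diones to 4-oxocyclooctanecarboxylic acid derivatives. The eight-membered ring is not closed by bond formation: it is the periphery C1–C8 of the bicycle and is set free by scission of the bridge bond, so no medium-ring closure has to be paid for. No stereocentre is created; C1 becomes CH2, and C3 to C8 and the side-chain centre are carried over unchanged. The step needs site selectivity (C9 against C2) and retention at C3: C2 is screened by the neighbouring sec-alkyl branch, the axial C4 substituent and the endo methyl at C8, whereas C9 is the exposed apex, and because C1 cannot form the stabilised central enolate (bridgehead double bond) no unreactive enolate competes, so cleavage should run at or below 0 °C. At that temperature and with a prompt acetic acid quench the hindered tertiary C3–H next to the liberated ketone should not exchange.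

Step 12
Reactants: 20 keto ester
Product: 22 keto lactone (γ-lactone cis-fused to the cyclooctanone, on the same ring face as side chain and cyclopropane CH2), via hydroxy ester 21 (not isolated)
Conditions: DDQ (1.3 equiv), CH2Cl2–pH 7 buffer, 0 °C → rt; dried organic phase, PPTS (cat.), rt
Reagents that add atoms: none
Why: Oxidative PMB cleavage with DDQ (hydride abstraction at the electron-rich benzylic position and hydrolysis of the oxocarbenium ion) frees the primary alcohol of 21, which sits cis to the ester on the adjacent ring carbon and closes to the γ-lactone by acid-catalysed transesterification, while ketone, alkene and cyclopropane are inert.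

Step 13
Reactants: 22 keto lactone
Product: 23 hydroxy lactone (R carbinol, OH cis to the side chain)
Conditions: LiBH(s-Bu)3 (L-Selectride, 1.2 equiv), THF, −78 °C; sat. aq. NH4Cl
Reagents that add atoms: none
Why: Sterically controlled ketone reduction with a bulky trialkylborohydride: side chain, lactone and cyclopropane CH2 occupy one ring face, so hydride should arrive from the opposite face, anti to the adjacent sec-alkyl branch, giving the alcohol cis to that branch as is general for 2-alkylcycloalkanones, and the lactone is not reduced at −78 °C.

Step 14
Reactants: 23 hydroxy lactone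
Product: 25 α-(phenylselanyl) hydroxy lactone (Se on the lactone α-carbon, syn to the H on the neighbouring ring-fusion carbon), via dilithio alkoxide enolate 24 (not isolated)
Conditions: LiN(i-Pr)2 (LDA, 2.3 equiv), THF, −78 °C; PhSeSePh (1.2 equiv), DMPU, −78 → −30 °C; sat. aq. NH4Cl
Reagents that add atoms: diphenyl diselenide, c1ccccc1[Se][Se]c1ccccc1
Why: α-Selenenylation of a lactone enolate through the alkoxide–enolate dianion, placed before acetylation because an acetate would not survive LDA and run with the diselenide because it does not add to the side-chain alkene; selenium is taken up on the enolate face that carries the H of the adjacent ring-fusion carbon, anti to the ring bond, which keeps the cis fusion and sets the quaternary centre with Se syn to that hydrogen.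

Step 15
Reactants: 25 α-(phenylselanyl) hydroxy lactone
Product: 26 α-(phenylselanyl) lactone acetate
Conditions: Ac2O, DMAP (cat.), pyridine, rt
Reagents that add atoms: acetic anhydride, CC(=O)OC(C)=O
Why: DMAP-catalysed acylation of the secondary alcohol with retention at the carbinol carbon, under conditions to which selenide, lactone and alkene are indifferent.

Step 16
Reactants: 26 α-(phenylselanyl) lactone acetate
Product: 28 butenolide acetate (target skeleton with the intact 6-methylhept-5-en-2-yl chain), via selenoxide 27 (not isolated)
Conditions: H2O2 (30 % aq., 3 equiv), pyridine, CH2Cl2, 0 °C → rt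
Reagents that add atoms: none
Why: Selenoxide syn elimination: selenium is oxidised much faster than the alkene, and the selenoxide removes the syn hydrogen on the CH2O-bearing carbon to give the tetrasubstituted butenolide, elimination toward the cyclopropane C–H being blocked by the strain of an alkylidenecyclopropane, so that both lactone ring-fusion centres vanish.

Step 17
Reactants: 28 butenolide acetate
Product: 29 target hydroperoxide CNP0205234.1
Conditions: O2, tetraphenylporphyrin (cat.), visible light, CH2Cl2, 0 °C; no reductive work-up
Reagents that add atoms: dioxygen, O=O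
Why: Schenck ene reaction: singlet oxygen attacks only the electron-rich trisubstituted alkene (the butenolide is electron-poor), and abstraction of an allylic CH2 hydrogen on the more crowded side of the alkene with allylic shift gives the tertiary hydroperoxide and the E-disubstituted double bond, the regioisomeric secondary hydroperoxide from methyl hydrogen abstraction being the expected co-product that is removed by chromatography.

Compound list
1 | cyclohex-2-en-1-one | O=C1C=CCCC1 | starting material
2 | methylzinc (S)-3-methylcyclohex-1-en-1-olate | C[Zn]OC1=C[C@@H](C)CCC1 | intermediate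
3 | (S)-3-methylcyclohexan-1-one | O=C1C[C@@H](C)CCC1 | intermediate
4 | lithium (S)-5-methylcyclohex-1-en-1-olate | [Li]OC1=CCC[C@H](C)C1 | intermediate
5 | (S)-5-methylcyclohex-2-en-1-one | O=C1C[C@@H](C)CC=C1 | intermediate
6 | (R)-9-methyl-1,4-dioxaspiro[4.5]dec-7-ene | O1CCOC12C[C@@H](C)C=CC2 | intermediate
7 | (1R,5R,6S)-5-methylspiro[bicyclo[4.1.0]heptane-3,2'-[1,3]dioxolane] | O1CCOC12C[C@@H](C)[C@@H]3C[C@@H]3C2 | intermediate
8 | (1R,5R,6S)-5-methylbicyclo[4.1.0]heptan-3-one | O=C1C[C@@H](C)[C@@H]2C[C@@H]2C1 | intermediate
9 | 1-[(1S,5R,6S)-5-methylbicyclo[4.1.0]hept-2-en-3-yl]pyrrolidine | C1CCN(C1)C2=C[C@H]3C[C@H]3[C@H](C)C2 | intermediate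
10 | (R)-citronellal | C[C@H](CCC=C(C)C)CC=O | starting material
11 | (R,E)-N-cyclohexyl-3,7-dimethyloct-6-en-1-imine | C[C@H](CCC=C(C)C)C/C=N/C1CCCCC1 | intermediate
12 | 2-[(4-methoxyphenyl)methoxy]acetaldehyde | COc1ccc(COCC=O)cc1 | starting material
13 | lithium azaenolate of 11 | [Li]N(C1CCCCC1)C=C[C@H](C)CCC=C(C)C | intermediate
14 | lithium aldolate of the β-hydroxy imine (mixture at the two new carbons) | [Li]OC(COCc1ccc(OC)cc1)C(C=NC2CCCCC2)[C@H](C)CCC=C(C)C | intermediate
15 | (E)-4-[(4-methoxybenzyl)oxy]-2-[(2R)-6-methylhept-5-en-2-yl]but-2-enal | O=C/C(=C/COCc1ccc(OC)cc1)[C@H](C)CCC=C(C)C | intermediate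
16 | (E)-4-[(4-methoxybenzyl)oxy]-2-[(2R)-6-methylhept-5-en-2-yl]but-2-enoic acid | OC(=O)/C(=C/COCc1ccc(OC)cc1)[C@H](C)CCC=C(C)C | intermediate
17 | (E)-4-[(4-methoxybenzyl)oxy]-2-[(2R)-6-methylhept-5-en-2-yl]but-2-enoyl chloride | ClC(=O)/C(=C/COCc1ccc(OC)cc1)[C@H](C)CCC=C(C)C | intermediate
18 | C9 pyrrolidinium-ylidene analogue of 19, chloride | [Cl-].O=C1[C@H]2[C@@H](C)[C@@H]3C[C@@H]3[C@H](C2=[N+]4CCCC4)[C@H](COCc5ccc(OC)cc5)[C@@H]1[C@H](C)CCC=C(C)C | intermediate
19 | 6,7-exo-cyclopropane-fused 8-endo-methyl-4-exo-{[(4-methoxybenzyl)oxy]methyl}-3-exo-[(2R)-6-methylhept-5-en-2-yl]bicyclo[3.3.1]nonane-2,9-dione | O=C1[C@H]2[C@@H](C)[C@@H]3C[C@@H]3[C@H](C2=O)[C@H](COCc4ccc(OC)cc4)[C@@H]1[C@H](C)CCC=C(C)C | intermediate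
20 | methyl 3-{[(4-methoxybenzyl)oxy]methyl}-7-methyl-4-[(2R)-6-methylhept-5-en-2-yl]-5-oxobicyclo[6.1.0]nonane-2-carboxylate | O=C1C[C@@H](C)[C@@H]2C[C@@H]2[C@H](C(=O)OC)[C@H](COCc3ccc(OC)cc3)[C@@H]1[C@H](C)CCC=C(C)C | intermediate
21 | methyl 3-(hydroxymethyl)-7-methyl-4-[(2R)-6-methylhept-5-en-2-yl]-5-oxobicyclo[6.1.0]nonane-2-carboxylate | O=C1C[C@@H](C)[C@@H]2C[C@@H]2[C@H](C(=O)OC)[C@H](CO)[C@@H]1[C@H](C)CCC=C(C)C | intermediate
22 | keto lactone (cis-fused γ-lactone on the cyclopropane-fused cyclooctanone) | O=C1C[C@@H](C)[C@@H]2C[C@@H]2[C@@H]3C(=O)OC[C@@H]3[C@@H]1[C@H](C)CCC=C(C)C | intermediate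
23 | hydroxy lactone (R carbinol, OH cis to side chain) | O[C@@H]1C[C@@H](C)[C@@H]2C[C@@H]2[C@@H]3C(=O)OC[C@@H]3[C@@H]1[C@H](C)CCC=C(C)C | intermediate
24 | dilithio alkoxide–lactone enolate of 23 | [Li]O[C@@H]1C[C@@H](C)[C@@H]2C[C@@H]2C3=C(O[Li])OC[C@@H]3[C@@H]1[C@H](C)CCC=C(C)C | intermediate
25 | α-(phenylselanyl) hydroxy lactone | O[C@@H]1C[C@@H](C)[C@@H]2C[C@@H]2[C@]3([Se]c4ccccc4)C(=O)OC[C@@H]3[C@@H]1[C@H](C)CCC=C(C)C | intermediate
26 | α-(phenylselanyl) lactone acetate | CC(=O)O[C@@H]1C[C@@H](C)[C@@H]2C[C@@H]2[C@]3([Se]c4ccccc4)C(=O)OC[C@@H]3[C@@H]1[C@H](C)CCC=C(C)C | intermediate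
27 | selenoxide of 26 | CC(=O)O[C@@H]1C[C@@H](C)[C@@H]2C[C@@H]2[C@]3([Se](=O)c4ccccc4)C(=O)OC[C@@H]3[C@@H]1[C@H](C)CCC=C(C)C | intermediate
28 | butenolide acetate with 6-methylhept-5-en-2-yl chain | CC(=O)O[C@@H]1C[C@@H](C)[C@@H]2C[C@@H]2C2=C(COC2=O)[C@@H]1[C@H](C)CCC=C(C)C | intermediate
29 | CNP0205234.1, tertiary allylic hydroperoxide | CC(=O)O[C@@H]1C[C@@H](C)[C@@H]2C[C@@H]2C2=C(COC2=O)[C@@H]1[C@H](C)C/C=C/C(C)(C)OO | target

Total step count: 17. Longest linear sequence: 14 steps (steps 1–6, then 10–17). Steps 7–9 form the three-step side branch.

Steps most likely to fail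

Step 10.
- **What may go wrong:**
  - The hindered, α-branched acid chloride may lose HCl to a vinylketene or stop at simple acylation.
  - The first C–C bond may form at the α-carbon next to CHMe.
  - The ketene released by the sigmatropic shift may not be captured at C1, so the second ring does not close.
- **Fallback (sets out from 9 and 15, comes back at 19):** the ring is closed at the aldehyde oxidation level by a reversible aldol reaction instead of an acylation.
  - Stork Michael addition of 9 to the enal 15 (MeCN, rt to 60 °C) follows the usual synclinal topology of enamine additions and so has the same sense as the sigmatropic route. After hydrolysis with aqueous acetic acid it should give the keto aldehyde F1.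
  - K2CO3 in MeOH then closes the only strain-free aldol (C1 onto the aldehyde) to the ketol F2, which cannot dehydrate because that would need a bridgehead alkene.
  - Dess–Martin periodinane in CH2Cl2 oxidises F2 to 19.

Step 11.
- **What may go wrong:**
  - The axial C4 substituent and the exo cyclopropane may slow addition at C9, letting methoxide add to C2 and reopen ring A to a cyclohexanone.
  - Prolonged exposure to base may exchange the C3 hydrogen after cleavage.
- **Fallback (sets out from 19, comes back at 22):** the nucleophile is made internal.
  - DDQ (CH2Cl2–pH 7 buffer) removes the PMB group first to give the hydroxymethyl dione F3, whose exo CH2OH lies syn-axial to the strained bridge carbonyl.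
  - With catalytic DBU in CH2Cl2 the five-membered hemiketal at C9 should form and fragment along the same C9–C1 bond. This gives the keto lactone 22 directly, without methoxide or methanol, and one step shorter.

Step 13.
- **What may go wrong:** poor facial selectivity of hydride delivery on the conformationally mobile cyclooctanone, or enolisation instead of reduction.
- **Fallback (sets out from 22, comes back at 23):** the carbinol configuration is corrected by substitution rather than set by reduction.
  - Whichever hydride gives it cleanly (for example NaBH4, MeOH, 0 °C) is used to make the epimeric alcohol F4.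
  - A Mitsunobu reaction (PPh3, DIAD, 4-nitrobenzoic acid, THF) inverts the carbinol carbon to the 4-nitrobenzoate F5.
  - Methanolysis (K2CO3, MeOH, then mildly acidic work-up to keep the lactone closed) gives 23.

Further compounds
F1 | step 10 | keto aldehyde, 2-substituted norcaranone bearing CH(CH2OPMB)CH(CHO)(side chain), formyl-bearing carbon unassigned | O=C1C[C@@H](C)[C@@H]2C[C@@H]2[C@H]1[C@H](COCc3ccc(OC)cc3)C(C=O)[C@H](C)CCC=C(C)C
F2 | step 10 | ketol, 2-hydroxy analogue of 19 (carbinol configuration unassigned, erased on oxidation) | OC1[C@H]2[C@@H](C)[C@@H]3C[C@@H]3[C@H](C2=O)[C@H](COCc4ccc(OC)cc4)[C@@H]1[C@H](C)CCC=C(C)C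
F3 | step 11 | hydroxymethyl dione, 19 without the PMB group | O=C1[C@H]2[C@@H](C)[C@@H]3C[C@@H]3[C@H](C2=O)[C@H](CO)[C@@H]1[C@H](C)CCC=C(C)C
F4 | step 13 | epimeric hydroxy lactone (S carbinol, OH trans to side chain) | O[C@H]1C[C@@H](C)[C@@H]2C[C@@H]2[C@@H]3C(=O)OC[C@@H]3[C@@H]1[C@H](C)CCC=C(C)C
F5 | step 13 | 4-nitrobenzoate of 23 | O=C(O[C@@H]1C[C@@H](C)[C@@H]2C[C@@H]2[C@@H]3C(=O)OC[C@@H]3[C@@H]1[C@H](C)CCC=C(C)C)c4ccc(cc4)[N+](=O)[O-]
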